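**Structural features**

The target is an achiral diaryl ether: two pentasubstituted benzene rings are joined only through one oxygen, which links C3 of ring A to C1' of ring B. Ring A carries CH2OH at C1, Br at C2, the ether oxygen at C3, OH at C4 and Br at C5; ring B carries the ether oxygen at C1', CH2OH at C2', Br at C4' and a catechol at C5' and C6'; C6 and C3' are the only ring CH positions. There is no stereocentre, so no stereocentres stand next to each other, and the ether axis is not expected to be configurationally stable although four ortho substituents flank it. The fragile groups are the two benzylic alcohols, each para to a free phenol (C1/C4–OH and C2'/C5'–OH) and therefore prone to ionise to quinone methides under acid or strong base, the catechol, which is oxidised by air once deprotonated, and the three C–Br bonds, which exclude hydrogenolysis, halogen–metal exchange and most cross-coupling. The real difficulty is the ether bond between two carbons that are each flanked on both sides, together with two different, unsymmetrical oxygen and bromine patterns that electrophilic substitution of a preformed diaryl ether cannot set. The key step exploits the sequence C6'(O)–C1'(O–aryl)–C2'(one-carbon unit) of ring B with the C5' oxygen para to C2': this is C3, C4 and C5 of a 2-pyrone-5-carboxylate (numbered O1, C2 lactone carbonyl, C3–C6), completed by the two carbons C4' and C5' of a ketene acetal. In this way the hindered ether is made earlier, as a vinylogous ester at pyrone C4, and benzene ring B is grown around it.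

**Logic of the disconnections**

19 ⇒ 18. The benzylic C–H bonds at the C1 and C2' carbons are removed, which leads back to an aldehyde on ring A and a methyl ester on ring B. The hydroxymethyl groups para to free phenols are the most labile feature and are therefore made last. The gain is two electron-withdrawing carbonyl groups that stabilise the phenols through the earlier steps. The forward step needs a hydride that reduces an ester deactivated by a para oxido group, leaves three C–Br bonds alone, and is worked up near neutrality.

18 ⇒ 17. The three phenolic O–H bonds (C4, C5', C6') are traced back to O–CH3 bonds. Methyl ethers are the only oxygen protection that the ring-forming chemistry supplies by itself. The forward ether cleavage must spare the methyl ester and the aldehyde, and it is placed before the reduction so that no benzylic alcohol meets a boron halide.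

17 ⇒ 16. The C4'–Br bond is cut. C4' is ortho to the C5' methoxy group and para to the ether oxygen, the most nucleophilic site of ring B, while ring A is deactivated. The gain is that the two-carbon partner of the ring construction can be the simplest one. The forward step must choose C4' over C3'.

16 ⇒ 11 + 12. The bonds C3'–C4' and C5'–C6' are cut, which takes ring B apart into a pyrone and a two-carbon unit. This is the largest simplification: the ether oxygen becomes a substituent on an electron-poor heterocycle and all other ring B substituents are already in place. The forward step needs one orientation of 12, enough electrophilicity in a pyrone that carries two donor oxygens, and a ring A formyl group that cannot react with 12; for that reason 11 holds the aldehyde as an acetal, which is removed in the work-up that gives 16.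

11 ⇒ 10 + 4. The bond between pyrone C4 and the aryl oxygen (the later C1'–O bond) is cut. At this stage the carbon is a vinylogous acyl carbon with a sulfonate leaving group, so the ether is made by addition–elimination instead of aryl–oxygen coupling. The two fragments are of similar size. The forward step needs a hindered phenoxide to attack C4 and not sulfur or C6.

10 ⇒ 9 ⇒ 7. First the O–S bond, then the lactone bond O1–C2 and the bond C5–C6 are cut, the C6 carbon coming from an orthoformate; 8 lies on the way. The ring reduces to an acyclic keto diester. The condensation must take place at the CH2 group and not at the methoxy-bearing carbon.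

7 ⇒ 6 ⇒ 5. The C–OCH3 bond is cut (carbenoid insertion into the O–H bond of methanol), then the C=N2 bond. This leads to a symmetrical commercial keto diester. Diazo transfer must stop after one of the two equivalent CH2 groups.

4 ⇒ 3 ⇒ 2 ⇒ 1. The acetal C–O bonds, the C2–Br bond and the O4–CH3 bond are cut in turn. The free C3 hydroxyl is the only group able to direct bromine to C2, so the C5 bromine has to be present from the start. The forward steps need O-methylation at the more acidic O4 and bromination ortho rather than para to the C3 hydroxyl.

**Other disconnections considered**

Alternative 1: The cut is at the ether bond O–C1' and at the C6' oxygen, which is replaced by a C6'–Si bond. In the forward step CsF would turn the silyl triflate A3 into a ring B aryne with the strained bond between C1' and C6'. The symmetric silylene A2, activated at silicon by fluoride, would add one oxygen to C1', and the aryl anion at C6' would be caught by silicon to give the seven-membered silylene A1.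
- In its favour: the step is convergent and metal-free, and all three bromines are already present. Because A2 is symmetric, either oxygen may add. The C6'–Si bond is a masked hydroxyl that a Tamao–Fleming oxidation (H2O2, KF, KHCO3) would convert to C6'–OH while freeing C4–OH. Both one-carbon units could finish as aldehydes, so that NaBH4 would suffice at the end; on this point alternative 1 is better than the chosen plan, which must reduce an ester on a triphenol.
- Against it: ring A arrives without its C1 carbon, so a late formylation must pick C1 (para to the freed C4–OH) over C6 on a ring deactivated by two bromines. The oxygen must add at C1' next to the bulky dioxolane, with only the inductive effect of the C5' methoxy group in support. Fluoride may simply cleave A2, after which the aryl anion would be protonated and the C6' oxygen lost. A3 is a pentasubstituted benzene that needs a long synthesis of its own.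
- Comparison: on structure, alternative 1 is equal in convergence and better in its use of a symmetric ring A piece, but A1 still lacks one carbon and one oxygen function, whereas 16 holds every carbon and oxygen of the target. On mechanism, both steps rely on polarisation, but the orientation of a ketene acetal on a coumalate is better founded than insertion of a 3,6-disubstituted aryne into an O–Si bond. On step economy, about five steps would follow A1 (oxidation, formylation, acetal removal, demethylation, reduction) against three after 16, and A3 adds further length.

Alternative 2: The cut is at the ether bond C3–O, to be formed by intramolecular phenol oxidation, with the C2' carbon bound to O4 as a lactone. In the forward step anodic oxidation of benzophenone A5 would join the ring B phenol oxygen to C3 of ring A to give the spiro dienone A6, and warming would move the acyl group from C3 to O4 to give depsidone A4.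
- In its favour: the ether bond is formed intramolecularly through a five-membered ring, which answers the steric problem better than the intermolecular addition–elimination of step 8. A4 holds the whole skeleton with all three bromines, so it is more complete than 16. Its lactone masks C4–OH and the C2' carbon together. Only demethylation and one hydride reduction would remain, two steps against three.
- Against it: A5 needs a diaryl ketone between C3 (flanked by Br and OH) and C2'. Friedel–Crafts acylation at such a position is unfavourable and organometallic routes clash with the bromines. The phenols of A5 are electron-poor, so the oxidation potential is high, the cathode may reduce C–Br bonds unless the cell is divided, and radical coupling may go to carbon or to the bromine-bearing C5. The acyl shift from A6 competes with other dienone rearrangements.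
- Comparison: on structure, alternative 2 is the better at the stage of its key product. On mechanism, radical-cation chemistry on polybrominated phenols is harder to predict than a polar cycloaddition. On step economy, it is shorter after the key step but longer and less secure before it.

Alternative 3: The cut is at C6'–C1' and C3'–C2', so ring B is again built around the ether, but from a furan and an alkyne. In the forward step furan A8 would add across the aryloxypropiolate A9 to give the oxanorbornadiene A10, and acid would open the oxygen bridge at C3'–O to give A7.
- In its favour: the ring A building block is the same phenol aldehyde as in the chosen plan (3), which is an equal point. No carbon nucleophile is present, so the aldehyde needs no acetal, which is better. A7 already carries the C4' bromine and a free C6' hydroxyl, so no late bromination is needed and two steps would follow instead of three, which is also better. The orientation is matched, since the nucleophilic furan carbon next to the methoxy group meets the alkyne carbon β to the ester.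
- Against it: A8 is not a stock chemical, and 3-alkoxyfurans are sensitive to acid and air. The aryloxy group of A9 donates into the triple bond and lowers its dienophilicity. Making A9 needs the same hindered phenoxide addition–elimination (onto a 3-halopropiolate) as step 8, so that difficulty is equal. Furan cycloadditions are reversible, A10 is crowded, and the heat or Lewis acid needed to force the addition also favours cycloreversion and furan decomposition. The bridge must open at C3'–O and not at C6'–O; the C5' methoxy group supports this, but a bromine or hydride shift could intervene.
- Comparison: on structure, alternative 3 is equal for ring A and better for ring B, which would be fully substituted in one step. On mechanism, it is less secure than the pyrone route, which loses CO2 irreversibly. On step economy, it is better after the key step and worse before it because of A8.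

Key step: step 9

Remarks on the chemistry (assumptions):
- The target is achiral; the stereocentres of 7, 8 and 13 are transient and racemic.
- The ring A formyl group is carried as a dimethyl acetal from 4 to 15. A free aryl aldehyde flanked by bromine would otherwise be exposed in step 9 to an excess of a hot, strongly nucleophilic ketene acetal. The acetal is removed in the work-up of that step.
- Ring A is built from 1 and not from 2-bromo-3-hydroxy-4-methoxybenzaldehyde. In that compound the free hydroxyl would direct a second bromine to C6 (para to OH), and after O-acylation the ring is too deactivated for clean bromination at C5. In 1 the C5 bromine is present from the start and the free C3 hydroxyl places the C2 bromine.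
- 1 is taken as purchasable; it is otherwise one demethylation (AlCl3, pyridine) from 5-bromovanillin.

**Route**

Step 1
Reactants: 1 3-bromo-4,5-dihydroxybenzaldehyde
Product: 2 3-bromo-5-hydroxy-4-methoxybenzaldehyde
Conditions: MeI (1.05 equiv), Li2CO3 (1.1 equiv), DMF, 40 °C
Reagents that add atoms: iodomethane CI
Why: Williamson ether synthesis under acidity control: the hydroxyl para to the formyl group and ortho to bromine is much the more acidic, so the weak base forms only that phenoxide and SN2 methylation should go to O4, as in selective 4-O-alkylation of 3,4-dihydroxybenzaldehydes; the limited amount of MeI guards against the dimethyl ether.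

Step 2
Reactants: 2 3-bromo-5-hydroxy-4-methoxybenzaldehyde
Product: 3 2,5-dibromo-3-hydroxy-4-methoxybenzaldehyde
Conditions: Br2 (1.05 equiv), NaOAc, AcOH, rt
Reagents that add atoms: bromine BrBr
Why: Electrophilic aromatic bromination directed by the free hydroxyl: of its two open positions the ortho carbon between OH and CHO (C2 of ring A) is the one attacked in the parent 3-hydroxy-4-methoxybenzaldehyde, and the para carbon C6 is further disfavoured here by the adjacent C5 bromine; NaOAc takes up HBr.

Step 3
Reactants: 3 2,5-dibromo-3-hydroxy-4-methoxybenzaldehyde
Product: 4 2,5-dibromo-3-(dimethoxymethyl)-6-methoxyphenol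
Conditions: HC(OMe)3 (3 equiv), MeOH, TsOH·H2O (cat.), 50 °C; then Et3N
Reagents that add atoms: trimethyl orthoformate COC(OC)OC; methanol CO
Why: Acid-catalysed acetalisation with the orthoformate as water scavenger; the phenol is not affected and the amine quench keeps the acetal intact, so the aldehyde is masked for step 9 at no extra cost in steps later on.

Step 4
Reactants: 5 dimethyl 3-oxopentanedioate
Product: 6 dimethyl 2-diazo-3-oxopentanedioate
Conditions: 4-acetamidobenzenesulfonyl azide (1.0 equiv), Et3N, MeCN, 0 °C → rt
Reagents that add atoms: 4-acetamidobenzenesulfonyl azide CC(=O)Nc1ccc(cc1)S(=O)(=O)N=[N+]=[N-]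
Why: Regitz diazo transfer to an active methylene; one equivalent of azide should limit the reaction to one of the two equivalent CH2 groups, because the diazo ketone formed activates the remaining CH2 less than the original ketone did.

Step 5
Reactants: 6 dimethyl 2-diazo-3-oxopentanedioate
Product: 7 dimethyl 2-methoxy-3-oxopentanedioate (racemic)
Conditions: Rh2(OAc)4 (1 mol %), MeOH (5 equiv), CH2Cl2, reflux
Reagents that add atoms: methanol CO
Why: Carbenoid O–H insertion of an α-diazo-β-keto ester catalysed by the divalent rhodium carboxylate Rh2(OAc)4 (oxonium ylide, then proton shift), a standard route to α-alkoxy-β-keto esters; the new stereocentre is formed racemic, is enolisable and vanishes in step 6.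

Step 6
Reactants: 7 dimethyl 2-methoxy-3-oxopentanedioate
Product: 9 methyl 4-hydroxy-3-methoxy-2-oxo-2H-pyran-5-carboxylate, via methoxymethylidene keto diester 8 (not isolated)
Conditions: HC(OMe)3 (2 equiv), Ac2O (3 equiv), 120 °C; concentrate; then 2 M HCl (aq), rt
Reagents that add atoms: trimethyl orthoformate COC(OC)OC; water O
Why: Alkoxymethylenation of the only CH2 flanked by ketone and ester gives 8 (the methoxy-bearing carbon has one hydrogen and cannot form an alkylidene); aqueous acid hydrolyses the enol ether and the hydroxymethylene oxygen lactonises onto the distal ester (6-exo-trig acyl substitution), which is the established way from 3-oxoglutarates to 4-hydroxy-2-pyrone-5-carboxylates.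

Step 7
Reactants: 9 methyl 4-hydroxy-3-methoxy-2-oxo-2H-pyran-5-carboxylate
Product: 10 methyl 3-methoxy-2-oxo-4-[(trifluoromethanesulfonyl)oxy]-2H-pyran-5-carboxylate
Conditions: Tf2O (1.1 equiv), Et3N, CH2Cl2, −78 → 0 °C
Reagents that add atoms: trifluoromethanesulfonic anhydride FC(F)(F)S(=O)(=O)OS(=O)(=O)C(F)(F)F
Why: O-sulfonylation of the acidic vinylogous carboxylic acid hydroxyl; 4-hydroxy-2-pyrones are routinely converted to 4-triflates under these conditions, and the product is used without delay.

Step 8
Reactants: 10 methyl 3-methoxy-2-oxo-4-[(trifluoromethanesulfonyl)oxy]-2H-pyran-5-carboxylate; 4 2,5-dibromo-3-(dimethoxymethyl)-6-methoxyphenol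
Product: 11 methyl 4-[2,5-dibromo-3-(dimethoxymethyl)-6-methoxyphenoxy]-3-methoxy-2-oxo-2H-pyran-5-carboxylate
Conditions: K2CO3 (1.5 equiv), MeCN, 0 °C → rt
Reagents that add atoms: none
Why: Conjugate addition–elimination (vinylogous acyl substitution): the phenoxide adds to C4, the β-carbon of the unsaturated lactone that bears the nucleofuge, and triflate leaves, as in the reactions of 4-sulfonyloxy-2-pyrones and 4-sulfonyloxycoumarins with heteroatom nucleophiles; the hindered ether is thus made at an activated sp2 carbon and not by aryl–oxygen coupling.

Step 9
Reactants: 11 methyl 4-[2,5-dibromo-3-(dimethoxymethyl)-6-methoxyphenoxy]-3-methoxy-2-oxo-2H-pyran-5-carboxylate; 12 1,1-dimethoxyethene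
Product: 16 methyl 2-(2,5-dibromo-3-formyl-6-methoxyphenoxy)-3,4-dimethoxybenzoate, via bridged lactone cycloadduct 13 (not isolated), via trimethoxycyclohexadiene ester 14 (not isolated), via dimethyl acetal benzoate 15 (not isolated)
Conditions: 12 (6 equiv), toluene, 100 °C, sealed tube; concentrate; then 1 M HCl, THF, rt
Reagents that add atoms: water O
Why: This is an inverse-electron-demand Diels–Alder reaction of a 2-pyrone-5-carboxylate with a ketene acetal, a known way to alkoxybenzoates: the nucleophilic CH2 of 12 bonds to pyrone C6, which is the β-carbon of the C5 acrylate unit and the δ-carbon of the lactone dienone, and the acetal carbon bonds to C3, so that C3'–C4' and C5'–C6' are formed in a concerted but strongly asynchronous (or zwitterionic stepwise) addition. The bridged lactone 13 should lose CO2 by retro-[4+2] cycloreversion to diene 14, which aromatises by 1,2-elimination of methanol from its CH2–C(OMe)2 unit to give 15. Ring B is therefore closed by an intermolecular [4+2] annulation in which pyrone C3–C6 supply four carbons and 12 supplies two, followed by extrusion of the lactone bridge. No stereocentre remains, since the two bridgehead centres of 13 arise racemic and are destroyed on aromatisation. The selectivity required is the orientation of 12, and it is secured by matched polarisation (C6 electrophilic, CH2 nucleophilic); the reverse orientation would pair the nucleophilic carbon with the oxygen-substituted, electron-rich C3. The C3 methoxy and C4 aryloxy donors make the diene less reactive than a plain coumalate, hence the excess of 12 and the heating, and the excess also takes up the liberated methanol as trimethyl orthoacetate so that it cannot displace the aryloxy group at C4. The ring A aldehyde stays masked as its dimethyl acetal during the heating and is released by the acidic work-up, which also completes the loss of methanol from any remaining 14.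

Step 10
Reactants: 16 methyl 2-(2,5-dibromo-3-formyl-6-methoxyphenoxy)-3,4-dimethoxybenzoate
Product: 17 methyl 5-bromo-2-(2,5-dibromo-3-formyl-6-methoxyphenoxy)-3,4-dimethoxybenzoate
Conditions: Br2 (1.1 equiv), NaOAc, AcOH, rt → 40 °C
Reagents that add atoms: bromine BrBr
Why: Electrophilic aromatic bromination at C4', which is ortho to the C5' methoxy group, para to the ether oxygen and meta to the ester, as 2,3,4-trialkoxybenzoates brominate at C5; C3' is ortho to the ester and is served only by the twisted central C6' methoxy group, and the single free position of ring A (C6) lies between CHO and Br on a deactivated ring.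

Step 11
Reactants: 17 methyl 5-bromo-2-(2,5-dibromo-3-formyl-6-methoxyphenoxy)-3,4-dimethoxybenzoate
Product: 18 methyl 5-bromo-2-(2,5-dibromo-3-formyl-6-hydroxyphenoxy)-3,4-dihydroxybenzoate
Conditions: BBr3 (8 equiv), CH2Cl2, −78 → 0 °C; then ice-water
Reagents that add atoms: none
Why: Lewis-acid cleavage of aryl methyl ethers (boron complexation, then SN2 attack of bromide on methyl); the diaryl ether is inert, and the methyl ester and the aryl aldehyde are expected to survive at or below 0 °C; the step precedes the reduction so that no benzylic alcohol is exposed to BBr3.

Step 12
Reactants: 18 methyl 5-bromo-2-(2,5-dibromo-3-formyl-6-hydroxyphenoxy)-3,4-dihydroxybenzoate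
Product: 19 6-bromo-3-[2,5-dibromo-6-hydroxy-3-(hydroxymethyl)phenoxy]-4-(hydroxymethyl)benzene-1,2-diol (CNP0104332.0)
Conditions: i-Bu2AlH (10 equiv), THF, −78 °C → rt; aq. KNaC4H4O6, then NaH2PO4 to pH 5
Reagents that add atoms: none
Why: Hydride reduction of ester and aldehyde to primary alcohols with i-Bu2AlH after the three phenols have been converted to aluminium phenoxides; this reagent does not attack aryl bromides under these conditions, and the tartrate and phosphate work-up avoids the acid that would ionise the two para-hydroxybenzylic alcohols.

**Compound list**

1 | 3-bromo-4,5-dihydroxybenzaldehyde | O=Cc1cc(Br)c(O)c(O)c1 | starting material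
2 | 3-bromo-5-hydroxy-4-methoxybenzaldehyde | COc1c(O)cc(C=O)cc1Br | intermediate
3 | 2,5-dibromo-3-hydroxy-4-methoxybenzaldehyde | COc1c(Br)cc(C=O)c(Br)c1O | intermediate
4 | 2,5-dibromo-3-(dimethoxymethyl)-6-methoxyphenol | COc1c(Br)cc(C(OC)OC)c(Br)c1O | intermediate
5 | dimethyl 3-oxopentanedioate | COC(=O)CC(=O)CC(=O)OC | starting material
6 | dimethyl 2-diazo-3-oxopentanedioate | COC(=O)CC(=O)C(=[N+]=[N-])C(=O)OC | intermediate
7 | dimethyl 2-methoxy-3-oxopentanedioate (racemic) | COC(=O)CC(=O)C(OC)C(=O)OC | intermediate
8 | dimethyl 2-methoxy-4-(methoxymethylidene)-3-oxopentanedioate (racemic, E/Z mixture, not isolated) | COC=C(C(=O)OC)C(=O)C(OC)C(=O)OC | intermediate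
9 | methyl 4-hydroxy-3-methoxy-2-oxo-2H-pyran-5-carboxylate | COC(=O)c1coc(=O)c(OC)c1O | intermediate
10 | methyl 3-methoxy-2-oxo-4-[(trifluoromethanesulfonyl)oxy]-2H-pyran-5-carboxylate | COC(=O)c1coc(=O)c(OC)c1OS(=O)(=O)C(F)(F)F | intermediate
11 | methyl 4-[2,5-dibromo-3-(dimethoxymethyl)-6-methoxyphenoxy]-3-methoxy-2-oxo-2H-pyran-5-carboxylate | COC(=O)c1coc(=O)c(OC)c1Oc1c(Br)c(C(OC)OC)cc(Br)c1OC | intermediate
12 | 1,1-dimethoxyethene | C=C(OC)OC | starting material
13 | methyl 5-[2,5-dibromo-3-(dimethoxymethyl)-6-methoxyphenoxy]-4,8,8-trimethoxy-3-oxo-2-oxabicyclo[2.2.2]oct-5-ene-6-carboxylate (racemic, one enantiomer written, not isolated) | COC(=O)C1=C(Oc3c(Br)c(C(OC)OC)cc(Br)c3OC)[C@@]2(OC)C(=O)O[C@@H]1CC2(OC)OC | intermediate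
14 | methyl 6-[2,5-dibromo-3-(dimethoxymethyl)-6-methoxyphenoxy]-4,4,5-trimethoxycyclohexa-1,5-diene-1-carboxylate (not isolated) | COC(=O)C1=CCC(OC)(OC)C(OC)=C1Oc1c(Br)c(C(OC)OC)cc(Br)c1OC | intermediate
15 | methyl 2-[2,5-dibromo-3-(dimethoxymethyl)-6-methoxyphenoxy]-3,4-dimethoxybenzoate (not isolated) | COC(=O)c1ccc(OC)c(OC)c1Oc1c(Br)c(C(OC)OC)cc(Br)c1OC | intermediate
16 | methyl 2-(2,5-dibromo-3-formyl-6-methoxyphenoxy)-3,4-dimethoxybenzoate | COC(=O)c1ccc(OC)c(OC)c1Oc1c(Br)c(C=O)cc(Br)c1OC | intermediate
17 | methyl 5-bromo-2-(2,5-dibromo-3-formyl-6-methoxyphenoxy)-3,4-dimethoxybenzoate | COC(=O)c1cc(Br)c(OC)c(OC)c1Oc1c(Br)c(C=O)cc(Br)c1OC | intermediate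
18 | methyl 5-bromo-2-(2,5-dibromo-3-formyl-6-hydroxyphenoxy)-3,4-dihydroxybenzoate | COC(=O)c1cc(Br)c(O)c(O)c1Oc1c(Br)c(C=O)cc(Br)c1O | intermediate
19 | 6-bromo-3-[2,5-dibromo-6-hydroxy-3-(hydroxymethyl)phenoxy]-4-(hydroxymethyl)benzene-1,2-diol | OCc1cc(Br)c(O)c(Oc2c(CO)cc(Br)c(O)c2O)c1Br | target

**Step count and risks**

Total: 12 steps. Longest linear sequence: 9 steps (5 to 19, steps 4 to 12); the ring A branch (steps 1 to 3) joins at step 8.

Least certain steps:

Step 9 (key step). The cycloaddition may be too slow, because the C3 and C4 oxygens make the pyrone a weaker acceptor. Oligomerisation of the ketene acetal, displacement of the aryloxy group at C4 by liberated methanol, or reversible closure of the zwitterion through the ester oxygen could then take over. The fallback sets out from 11 and replaces the ketene acetal by an ynol ether, ethoxyethyne (toluene, 90 °C, sealed tube). Its cycloadduct aromatises by loss of CO2 alone, so no elimination is needed and no alcohol is released. The same polarisation (CH terminus to C6, C–OEt to C3) should give methyl 2-[2,5-dibromo-3-(dimethoxymethyl)-6-methoxyphenoxy]-4-ethoxy-3-methoxybenzoate F1. The same acidic work-up gives methyl 2-(2,5-dibromo-3-formyl-6-methoxyphenoxy)-4-ethoxy-3-methoxybenzoate F2. Bromination as in step 10 gives methyl 5-bromo-2-(2,5-dibromo-3-formyl-6-methoxyphenoxy)-4-ethoxy-3-methoxybenzoate F3. BBr3 cleaves the ethyl ether along with the methyl ethers, and the route is rejoined at 18.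

Step 8. The hindered phenoxide may attack the sulfur of the triflate (S–O cleavage, which returns the pyronolate of 9), or it may attack C6 and open the lactone. The fallback sets out from 9 and uses a vinylogous acid chloride, in which carbon is the only electrophilic site at C4. POCl3 and Et3N at 80 °C should give methyl 4-chloro-3-methoxy-2-oxo-2H-pyran-5-carboxylate F4. This is combined with 4 (Cs2CO3, DMF, rt to 50 °C) and the route is rejoined at 11.

Step 6. The orthoformate may react at the methoxy-bearing carbon, or the α-methoxy ester arm may be lost by retro-Claisen cleavage or decarboxylation in hot anhydride or aqueous acid, so that lactonisation fails. The fallback sets out from 5 and builds the ring before the methoxy group is introduced. HC(OMe)3 and Ac2O give dimethyl 2-(methoxymethylidene)-3-oxopentanedioate F5. Aqueous HCl closes it to methyl 4-hydroxy-2-oxo-2H-pyran-5-carboxylate F6. Diazo transfer at C3 (4-acetamidobenzenesulfonyl azide, Et3N) gives methyl 3-diazo-2,4-dioxo-3,4-dihydro-2H-pyran-5-carboxylate F7. O–H insertion with Rh2(OAc)4 and methanol rejoins the route at 9.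

Step 11. BBr3 may also cleave the methyl ester or convert the aldehyde into a benzal bromide on long exposure, or demethylation may stay incomplete if the mixture is kept too cold. The fallback sets out from 17 and reverses the order of the last two operations. i-Bu2AlH reduces ester and aldehyde to {5-bromo-2-[2,5-dibromo-3-(hydroxymethyl)-6-methoxyphenoxy]-3,4-dimethoxyphenyl}methanol F8. BBr3 then gives 6-bromo-4-(bromomethyl)-3-[2,5-dibromo-3-(bromomethyl)-6-hydroxyphenoxy]benzene-1,2-diol F9. Solvolysis of F9 in dilute aqueous acetone over CaCO3 rejoins the route at 19.

Step 12. The ester is conjugated to the para aluminium phenoxide at C5', so its reduction may stall at the aldehyde stage; forcing it may cost a bromine, and the product may ionise to a quinone methide during work-up. The fallback sets out from 18 and changes the reduction from nucleophilic to electrophilic hydride. Saponification (LiOH, degassed THF/H2O) gives 5-bromo-2-(2,5-dibromo-3-formyl-6-hydroxyphenoxy)-3,4-dihydroxybenzoic acid F10. BH3·THF then reduces acid and aldehyde without touching C–Br bonds and without being slowed by the phenols, and the route is rejoined at 19.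

**Further compounds**

F1 | step 9 | methyl 2-[2,5-dibromo-3-(dimethoxymethyl)-6-methoxyphenoxy]-4-ethoxy-3-methoxybenzoate | CCOc1ccc(C(=O)OC)c(Oc2c(Br)c(C(OC)OC)cc(Br)c2OC)c1OC
F2 | step 9 | methyl 2-(2,5-dibromo-3-formyl-6-methoxyphenoxy)-4-ethoxy-3-methoxybenzoate | CCOc1ccc(C(=O)OC)c(Oc2c(Br)c(C=O)cc(Br)c2OC)c1OC
F3 | step 9 | methyl 5-bromo-2-(2,5-dibromo-3-formyl-6-methoxyphenoxy)-4-ethoxy-3-methoxybenzoate | CCOc1c(Br)cc(C(=O)OC)c(Oc2c(Br)c(C=O)cc(Br)c2OC)c1OC
F4 | step 8 | methyl 4-chloro-3-methoxy-2-oxo-2H-pyran-5-carboxylate | COC(=O)c1coc(=O)c(OC)c1Cl
F5 | step 6 | dimethyl 2-(methoxymethylidene)-3-oxopentanedioate | COC=C(C(=O)OC)C(=O)CC(=O)OC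
F6 | step 6 | methyl 4-hydroxy-2-oxo-2H-pyran-5-carboxylate | COC(=O)c1coc(=O)cc1O
F7 | step 6 | methyl 3-diazo-2,4-dioxo-3,4-dihydro-2H-pyran-5-carboxylate | COC(=O)C1=COC(=O)C(=[N+]=[N-])C1=O
F8 | step 11 | {5-bromo-2-[2,5-dibromo-3-(hydroxymethyl)-6-methoxyphenoxy]-3,4-dimethoxyphenyl}methanol | COc1c(Br)cc(CO)c(Oc2c(Br)c(CO)cc(Br)c2OC)c1OC
F9 | step 11 | 6-bromo-4-(bromomethyl)-3-[2,5-dibromo-3-(bromomethyl)-6-hydroxyphenoxy]benzene-1,2-diol | Oc1c(Br)cc(CBr)c(Oc2c(Br)c(CBr)cc(Br)c2O)c1O
F10 | step 12 | 5-bromo-2-(2,5-dibromo-3-formyl-6-hydroxyphenoxy)-3,4-dihydroxybenzoic acid | OC(=O)c1cc(Br)c(O)c(O)c1Oc1c(Br)c(C=O)cc(Br)c1O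
A1 | alternative 1 | ring-expanded diisopropylsilylene (dibenzo-fused 1,5-dioxa-2-silepine; Si between O4 of ring A and C6', ether O between C3 and C1', Br at C2, C5 and C4', 1,3-dioxolan-2-yl at C2', OMe at C5') | CC(C)[Si]1(C(C)C)Oc2c(Br)ccc(Br)c2Oc2c(C3OCCO3)cc(Br)c(OC)c21
A2 | alternative 1 | 4,7-dibromo-2,2-di(propan-2-yl)-1,3,2-benzodioxasilole | CC(C)[Si]1(C(C)C)Oc2c(Br)ccc(Br)c2O1
A3 | alternative 1 | 4-bromo-6-(1,3-dioxolan-2-yl)-3-methoxy-2-(trimethylsilyl)phenyl trifluoromethanesulfonate | COc1c(Br)cc(C2OCCO2)c(OS(=O)(=O)C(F)(F)F)c1[Si](C)(C)C
A4 | alternative 2 | methyl 2,6,9-tribromo-3,4-dimethoxy-11-oxo-11H-dibenzo[b,e][1,4]dioxepine-7-carboxylate | COC(=O)c1cc(Br)c2OC(=O)c3cc(Br)c(OC)c(OC)c3Oc2c1Br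
A5 | alternative 2 | methyl 2,5-dibromo-3-(5-bromo-2-hydroxy-3,4-dimethoxybenzoyl)-4-hydroxybenzoate | COC(=O)c1cc(Br)c(O)c(C(=O)c2cc(Br)c(OC)c(OC)c2O)c1Br
A6 | alternative 2 | methyl 2',5,5'-tribromo-6,7-dimethoxy-3,6'-dioxo-3H-spiro[1-benzofuran-2,1'-cyclohexa-2',4'-diene]-3'-carboxylate (racemic) | COC(=O)C1=C(Br)C2(Oc3c(OC)c(OC)c(Br)cc3C2=O)C(=O)C(Br)=C1
A7 | alternative 3 | methyl 5-bromo-2-(2,5-dibromo-3-formyl-6-methoxyphenoxy)-3-hydroxy-4-methoxybenzoate | COC(=O)c1cc(Br)c(OC)c(O)c1Oc1c(Br)c(C=O)cc(Br)c1OC
A8 | alternative 3 | 3-bromo-4-methoxyfuran | COc1cocc1Br
A9 | alternative 3 | methyl 3-(2,5-dibromo-3-formyl-6-methoxyphenoxy)prop-2-ynoate | COC(=O)C#COc1c(Br)c(C=O)cc(Br)c1OC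
A10 | alternative 3 | methyl 6-bromo-3-(2,5-dibromo-3-formyl-6-methoxyphenoxy)-5-methoxy-7-oxabicyclo[2.2.1]hepta-2,5-diene-2-carboxylate (racemic, one enantiomer written) | COC(=O)C1=C(Oc3c(Br)c(C=O)cc(Br)c3OC)[C@@H]2O[C@H]1C(Br)=C2OC
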